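## The problem

Target 24 is an isoflavone in which a 7-hydroxychromen-4-one (rings A and C) carries at C3 a fully differentiated benzene (ring B) that is itself fused to a 2,2-dimethyl-2H-pyran (ring D), so that ring B appears as a 2,2-dimethylchromene attached through its C5. The two halves are joined by one aryl–C3 bond whose ring B carbon is flanked by the C4–H of the pyran ring. Ring B bears three neighbouring oxygens that must end as three different functions: the pyran oxygen (on C8a), a free hydroxyl (C8) and a methyl ether (C7). There is no stereocentre, so nothing has to be controlled in space; the difficulty lies in regiochemistry and functional group tolerance. The C3=C4 bond of ring D is an electron-rich styrene (para to the C7 methoxy group through C4a). Strong protic or Lewis acids protonate it and catalytic hydrogenation saturates it, which excludes hot BF3·OEt2 acylations and benzyl ethers that are removed with H2. Ring C opens under hydroxide and the free phenols are sensitive to oxidants, so the late steps have to be neutral or only briefly acidic. The enabling feature is that ring A is a resorcinol whose two oxygens (O1 on C8a and the hydroxyl on C7) stand ortho and para to C4a, the carbon that bears the C4 carbonyl. This is the pattern formed when a 1,1,3-trioxygenated butadiene adds across an ynone, so ring A can be built from open-chain carbons under neutral conditions after ring D is in place.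

## Retrosynthesis

**24 from 23.** The last cut is the acetal C–O bond of a methoxymethyl (MOM) ether on the C8 oxygen of the chromene. An acetal is preferred to a benzyl ether because hydrogenolysis would saturate C3=C4 of ring D, and to a silyl ether because a silyl group can migrate between the neighbouring oxygens of ring B under base. The forward step needs only brief dilute acid, which 2,2-dimethylchromenes normally tolerate.

**23 from 21.** Ring C is opened at O1–C2 and C2–C3, which removes one carbon at the formate oxidation level and leaves deoxybenzoin 21. The neighbouring choice, a cross-coupling that makes the C3–aryl bond on a 3-halochromone, would join two hindered partners, since the ring B carbon is ortho to the pyran C4. In 21 that bond is already an unstrained CH2–aryl bond. The forward reaction asks for enaminone 22 to form at the CH2 group and for the ortho phenol to close onto it.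

**21 from 14 and 18 (key disconnection).** Ring A is taken apart at C4a–C8a and C5–C6, giving terminal ynone 14 and the 1,1,3-trioxygenated diene 18. The usual neighbours are acid-mediated acylation of a preformed dihydroxybenzene with an arylacetic acid or nitrile, or addition of a protected aryl metal, which needs two further protecting groups. The first would destroy ring D and the MOM acetal; the second lengthens the endgame. The cycloaddition makes ring A with both oxygens free and correctly placed, under neutral thermal conditions. It must go with one orientation (CH2 terminus of 18 to the terminal alkyne carbon of 14), and it must be faster than enolisation of the benzylic CH2 of 14. It then aromatises through cycloadduct 19 and bis-silyl ether 20.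

**14 from 11 and 12.** The bond between the carbonyl carbon and the alkyne is cut after adjusting the oxidation level: ynone 14 comes from carbinol 13, and 13 from arylacetaldehyde 11 and ethynylmagnesium bromide 12. Direct acylation of an acetylide with an arylacetic acid derivative is the alternative, but it needs a separate synthesis of that acid and suffers from enolisation. Addition to the aldehyde followed by a neutral oxidation is simpler, and 11 has only one functional group beyond the protected chromene.

**11 from 7.** The benzylic CH2 of 11 is the former aldehyde carbon of chromene aldehyde 7, extended by one carbon through alkene 8 and primary alcohol 10 (methylenation, anti-Markovnikov hydroboration via borane 9, oxidation). A methoxymethylene Wittig reaction followed by hydrolysis would reach 11 in one step fewer, but it exposes the MOM acetal, ring D and the enolisable aldehyde 11 to aqueous acid. The three-step sequence keeps every step before the last one neutral or basic. It depends on the borane preferring the terminal vinyl group to the chromene double bond.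

**7 from 4, and 4 from 2, 3 and 1.** Ring D is cut at C4–C4a and O1–C2, giving aryl 1,1-dimethylpropargyl ether 4. Its thermal rearrangement through allenylphenol 5 and quinone methide 6 can reach only one ortho carbon, because the other carries the MOM ether. Ether 4 comes from phenol 2 and chloride 3, and 2 from 5-hydroxyvanillin 1. In 1 the hydroxyl para to the formyl group is the more acidic, so it takes the MOM group first and leaves the meta hydroxyl for the propargyl unit. The oxygen pattern of ring B, the side of pyran fusion and the one-carbon handle are thus all present in a commercial benzaldehyde.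

**18 from 15.** The diene is the bis-silyl dienol ether of methyl acetoacetate 15, made by two successive O-silylations through silyl enol ether 16 and lithium dienolate 17.

## Roads not taken

**Alternative 1:** The cut removes C2–C3, C3–C1' and O1–C2 at once. In the forward step, acetophenone A2 and DMF dimethyl acetal give enaminone A5 in the flask, and Ag2O oxidises 3-methoxycatechol A3 to ortho-quinone A4. The alpha carbon of A5 adds to C5 of A4 and the ring A phenol closes ring C with loss of dimethylamine, giving isoflavone A1.
- Merits: three bonds and the whole isoflavone skeleton form in one operation from commercial pieces. No benzylic homologation is needed, and the hindered C3–aryl bond is made by conjugate addition, not by cross-coupling. In step count to the isoflavone core this road is clearly better than the chosen plan.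
- Weak points for this target: A1 has a free catechol and no ring D. Its two hydroxyls are no longer distinguished by a para formyl group, yet the dimethylpropargyl unit must go on the C3' oxygen alone and the C4' oxygen must end free. The catechol of A1 is exposed to the same oxidant that formed it. The C7 benzyl ether cannot be removed with H2 once ring D exists.
- Comparison: the chosen plan is longer. Against that, it settles the oxygen pattern and the position of ring D on a small aldehyde where the para formyl group gives the selectivity, and it never has an oxidant beside a free catechol.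

**Alternative 2:** The cut is the aryl C–O bond of the pyran. In the forward step, Z-alkenol bromide A7 is cyclised with Pd(OAc)2, a bulky di-tert-butylbiarylphosphine and Cs2CO3 to chromene aldehyde A6, which is the same structure as compound 7.
- Merits: the route starts from inexpensive 5-bromovanillin A8, in which the bromine marks the future pyran oxygen, so no catechol has to be differentiated. It also avoids thermolysis at 180 °C. In these two respects it is as good as or better than steps 1 to 3.
- Weak points: A7 needs a carbon substituent between the formyl group and the bromine. That requires a regioselective halogenation, a chemoselective alkynylation beside the aryl bromide and a Z-selective semireduction, about five steps against three. The ring closure asks a hindered tertiary alkoxide to undergo C–O reductive elimination at palladium, and its allylic tertiary alcohol can instead ionise or dehydrate.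
- Comparison: this road only delivers compound 7 and leaves rings A and C to be made in the same way. The chosen plan reaches 7 in fewer steps by a cascade whose regiochemistry is forced by the substitution.

**Alternative 3:** The cut is the same as in step 3 of the chosen plan (C2'–CH and O–CMe2 of ring D) but is made last, on the complete isoflavone. Heating propargyl ether A10 in N,N-diethylaniline gives A9 by a [3,3] shift and oxa-6π closure.
- Merits: ring D is absent until the end, so every earlier step, including a classical acid-mediated deoxybenzoin synthesis, may use strong acid. The ring A and ring C chemistry is fully tested, which is a real advantage over the unproven cycloaddition of step 11. The pericyclic cascade is the same reaction type that the chosen plan relies on.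
- Weak points: the benzyl ethers of A9 cannot be removed with H2 without saturating C3=C4 of ring D, and BCl3-type cleavage attacks the chromene. The ring B building block with three differentiated oxygens and a homologated side chain still has to be made, so the step count is not lower. The rearrangement must also deliver carbon to a position next to the bulky chromenone.
- Comparison: with acetal or silyl ethers in place of benzyl this road would be a serious competitor. The chosen plan sets against it a ring A construction under neutral conditions, a pyran cascade run on a simple aldehyde, and a single protecting group that is removed in the last step.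

Key step: step 11

Remark on the chemistry: diene 18 is drawn as its (1Z) isomer; the geometry is of no consequence because this carbon becomes aromatic. Carbinol 13 is racemic and its stereocentre is removed in step 8; the target has no stereocentre.

## Route

Step 1
Reactants: 1 3,4-dihydroxy-5-methoxybenzaldehyde (5-hydroxyvanillin)
Product: 2 3-hydroxy-5-methoxy-4-(methoxymethoxy)benzaldehyde
Conditions: MOMCl (1.05 equiv), K2CO3 (1.1 equiv), acetone, 0 °C to rt
Reagents that add atoms: chloromethyl methyl ether (MOMCl), COCCl
Why: O-alkylation of the more acidic phenol (Williamson-type acetal formation): the 4-hydroxyl is para to the formyl group and is ionised first by one equivalent of K2CO3, and selective 4-O-alkylation of 3,4-dihydroxybenzaldehydes is standard.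

Step 2
Reactants: 2 3-hydroxy-5-methoxy-4-(methoxymethoxy)benzaldehyde; 3 3-chloro-3-methylbut-1-yne
Product: 4 3-methoxy-4-(methoxymethoxy)-5-[(2-methylbut-3-yn-2-yl)oxy]benzaldehyde
Conditions: K2CO3, KI, CuI (cat.), acetone, 56 °C
Reagents that add atoms: none
Why: Copper-assisted O-propargylation of the phenoxide by the tertiary propargylic chloride, the usual entry to aryl 1,1-dimethylpropargyl ethers; only one hydroxyl is free.

Step 3
Reactants: 4 3-methoxy-4-(methoxymethoxy)-5-[(2-methylbut-3-yn-2-yl)oxy]benzaldehyde
Product: 7 7-methoxy-8-(methoxymethoxy)-2,2-dimethyl-2H-chromene-5-carbaldehyde, via ortho-allenylphenol 5 (not isolated), via ortho-quinone methide 6 (not isolated)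
Conditions: PhNEt2, 180 °C
Reagents that add atoms: none
Why: Aromatic propargyl Claisen rearrangement ([3,3]) to the only free ortho carbon (the other carries the MOM ether), enolisation to 5, 1,5-hydrogen shift to 6 and oxa-6π electrocyclisation; the gem-dimethyl group speeds each stage and the acetal tolerates the hot amine solvent.

Step 4
Reactants: 7 7-methoxy-8-(methoxymethoxy)-2,2-dimethyl-2H-chromene-5-carbaldehyde
Product: 8 5-ethenyl-7-methoxy-8-(methoxymethoxy)-2,2-dimethyl-2H-chromene
Conditions: Ph3PCH3Br, KOtBu, THF, 0 °C to rt
Reagents that add atoms: methyltriphenylphosphonium bromide, C[P+](c1ccccc1)(c1ccccc1)c1ccccc1.[Br-]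
Why: Wittig methylenation of an aromatic aldehyde with the non-stabilised ylide; the basic medium leaves the MOM acetal and the chromene untouched.

Step 5
Reactants: 8 5-ethenyl-7-methoxy-8-(methoxymethoxy)-2,2-dimethyl-2H-chromene
Product: 10 2-[7-methoxy-8-(methoxymethoxy)-2,2-dimethyl-2H-chromen-5-yl]ethan-1-ol, via B-alkyl-9-BBN adduct 9 (not isolated)
Conditions: 9-BBN, THF, 0 °C to rt; then NaOH, H2O2, H2O, 0 °C to rt
Reagents that add atoms: 9-borabicyclo[3.3.1]nonane (9-BBN), B1C2CCCC1CCC2 (its boron and ring are held only in 9); hydrogen peroxide, OO (the hydroxyl oxygen of 10)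
Why: Anti-Markovnikov hydroboration–oxidation (Brown): 9-BBN places boron on the terminal carbon of the monosubstituted vinyl group far faster than it attacks the cis-disubstituted, conjugated chromene double bond next to a quaternary carbon, and alkaline peroxide replaces boron by hydroxyl.

Step 6
Reactants: 10 2-[7-methoxy-8-(methoxymethoxy)-2,2-dimethyl-2H-chromen-5-yl]ethan-1-ol
Product: 11 [7-methoxy-8-(methoxymethoxy)-2,2-dimethyl-2H-chromen-5-yl]acetaldehyde
Conditions: Dess–Martin periodinane (DMP), NaHCO3, CH2Cl2, 0 °C to rt
Reagents that add atoms: none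
Why: Dess–Martin oxidation of a primary alcohol under buffered, neutral conditions gives the arylacetaldehyde without acid or base that would enolise it; 11 is used at once.

Step 7
Reactants: 11 [7-methoxy-8-(methoxymethoxy)-2,2-dimethyl-2H-chromen-5-yl]acetaldehyde; 12 ethynylmagnesium bromide
Product: 13 1-[7-methoxy-8-(methoxymethoxy)-2,2-dimethyl-2H-chromen-5-yl]but-3-yn-2-ol (racemic)
Conditions: THF, −78 to 0 °C; then aq. NH4Cl
Reagents that add atoms: none
Why: Grignard 1,2-addition of the acetylide to the aldehyde; the weakly basic sp carbanion at low temperature favours addition over enolisation, and the carbinol stereocentre forms as a racemate that step 8 removes.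

Step 8
Reactants: 13 1-[7-methoxy-8-(methoxymethoxy)-2,2-dimethyl-2H-chromen-5-yl]but-3-yn-2-ol
Product: 14 1-[7-methoxy-8-(methoxymethoxy)-2,2-dimethyl-2H-chromen-5-yl]but-3-yn-2-one
Conditions: DMP, NaHCO3, CH2Cl2, 0 °C
Reagents that add atoms: none
Why: Dess–Martin oxidation of the secondary propargylic alcohol to the terminal ynone under buffered conditions; the oxidant spares the chromene alkene and the alkyne, and 14 is taken on without storage.

Step 9
Reactants: 15 methyl acetoacetate
Product: 16 methyl 3-[(trimethylsilyl)oxy]but-2-enoate (E/Z mixture)
Conditions: Me3SiCl, Et3N, hexane, rt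
Reagents that add atoms: chlorotrimethylsilane, C[Si](C)(C)Cl
Why: O-silylation of the enol of the beta-keto ester (silyl enol ether formation) with the amine as acid scavenger.

Step 10
Reactants: 16 methyl 3-[(trimethylsilyl)oxy]but-2-enoate
Product: 18 (1Z)-1-methoxy-1,3-bis[(trimethylsilyl)oxy]buta-1,3-diene, via lithium dienolate 17 (not isolated)
Conditions: LiN(iPr)2, THF, −78 °C; then Me3SiCl, −78 to 0 °C
Reagents that add atoms: chlorotrimethylsilane, C[Si](C)(C)Cl; lithium diisopropylamide, [Li+].CC(C)[N-]C(C)C (its lithium is held only in 17)
Why: Gamma-deprotonation of the vinylogous ester gives extended dienolate 17, which is silylated on oxygen; this is the standard preparation of bis-silyl dienol ethers of acetoacetates.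

Step 11
Reactants: 14 1-[7-methoxy-8-(methoxymethoxy)-2,2-dimethyl-2H-chromen-5-yl]but-3-yn-2-one; 18 (1Z)-1-methoxy-1,3-bis[(trimethylsilyl)oxy]buta-1,3-diene
Product: 21 1-(2,4-dihydroxyphenyl)-2-[7-methoxy-8-(methoxymethoxy)-2,2-dimethyl-2H-chromen-5-yl]ethan-1-one, via cyclohexadiene cycloadduct 19 (not isolated), via bis(trimethylsilyl) aryl ether 20 (not isolated)
Conditions: PhMe, rt to 80 °C; then MeOH, PPTS (cat.), rt
Reagents that add atoms: none
Why: Diels–Alder cycloaddition followed by eliminative aromatisation, the known route from 1,1,3-trioxygenated butadienes and acetylenic ketones to resorcinol ketones. The six-membered ring A is closed by an intermolecular, concerted but asynchronous [4+2] cycloaddition: the unsubstituted CH2 terminus of 18, the most nucleophilic site, bonds to the terminal alkyne carbon of 14 (the future C5–C6 bond) and the ketene acetal carbon bonds to the carbon alpha to the carbonyl (the future C4a–C8a bond). This orientation puts one oxygen ortho and one para to the acyl group; it follows from the polarisation of both partners and needs no catalyst, and leaving out any Lewis acid also avoids attack at the carbonyl carbon, which would lead by a [3+3] condensation to a salicylate. Cycloadduct 19 is a 1,4-cyclohexadiene with a mixed silyl methyl ketal; 1,4-elimination of methanol across the ring gives aromatic bis-silyl ether 20, and methanolysis with a trace of PPTS frees both phenols. The ketal carbon of 19 is the only stereocentre formed and it is lost on aromatisation, so no stereocontrol is needed. The selectivity asked for is cycloaddition in preference to enolisation or O-silylation at the doubly activated CH2 of 14, which the base-free medium, an excess of diene and the high reactivity of the unhindered terminal ynone should secure. The MOM acetal and the chromene do not react with the electron-rich diene and meet no acid stronger than PPTS in methanol.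

Step 12
Reactants: 21 1-(2,4-dihydroxyphenyl)-2-[7-methoxy-8-(methoxymethoxy)-2,2-dimethyl-2H-chromen-5-yl]ethan-1-one
Product: 23 7-hydroxy-3-[7-methoxy-8-(methoxymethoxy)-2,2-dimethyl-2H-chromen-5-yl]-4H-chromen-4-one, via enaminone 22 (not isolated)
Conditions: Me2NCH(OMe)2 (3 equiv), THF, 65 °C
Reagents that add atoms: N,N-dimethylformamide dimethyl acetal, COC(OC)N(C)C
Why: Enaminone formation at the activated CH2 of the deoxybenzoin, then 6-endo addition–elimination of the ortho phenol with loss of dimethylamine, the standard isoflavone ring closure; the para hydroxyl and the MOM acetal are spectators in the neutral medium.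

Step 13
Reactants: 23 7-hydroxy-3-[7-methoxy-8-(methoxymethoxy)-2,2-dimethyl-2H-chromen-5-yl]-4H-chromen-4-one
Product: 24 7-hydroxy-3-(8-hydroxy-7-methoxy-2,2-dimethyl-2H-chromen-5-yl)-4H-chromen-4-one
Conditions: HCl (1 M in MeOH), 40 °C, short reaction time
Reagents that add atoms: none
Why: Acid-catalysed solvolysis of the aryl methoxymethyl acetal (transacetalisation to dimethoxymethane), the usual way to unmask phenols beside 2,2-dimethylchromenes; the reaction is stopped once 23 is consumed so that C3=C4 of ring D does not add methanol.

## Compound list

1 | 3,4-dihydroxy-5-methoxybenzaldehyde (5-hydroxyvanillin) | COc1cc(C=O)cc(O)c1O | starting material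
2 | 3-hydroxy-5-methoxy-4-(methoxymethoxy)benzaldehyde | COCOc1c(O)cc(C=O)cc1OC | intermediate
3 | 3-chloro-3-methylbut-1-yne | CC(C)(Cl)C#C | starting material
4 | 3-methoxy-4-(methoxymethoxy)-5-[(2-methylbut-3-yn-2-yl)oxy]benzaldehyde | COCOc1c(OC)cc(C=O)cc1OC(C)(C)C#C | intermediate
5 | 3-hydroxy-5-methoxy-4-(methoxymethoxy)-2-(3-methylbuta-1,2-dien-1-yl)benzaldehyde | COCOc1c(OC)cc(C=O)c(C=C=C(C)C)c1O | intermediate (not isolated)
6 | (6Z)-3-methoxy-4-(methoxymethoxy)-6-(3-methylbut-2-en-1-ylidene)-5-oxocyclohexa-1,3-diene-1-carbaldehyde | COCOC1=C(OC)C=C(C=O)/C(=C/C=C(C)C)C1=O | intermediate (not isolated)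
7 | 7-methoxy-8-(methoxymethoxy)-2,2-dimethyl-2H-chromene-5-carbaldehyde | COCOc1c(OC)cc(C=O)c2C=CC(C)(C)Oc12 | intermediate
8 | 5-ethenyl-7-methoxy-8-(methoxymethoxy)-2,2-dimethyl-2H-chromene | COCOc1c(OC)cc(C=C)c2C=CC(C)(C)Oc12 | intermediate
9 | 9-{2-[7-methoxy-8-(methoxymethoxy)-2,2-dimethyl-2H-chromen-5-yl]ethyl}-9-borabicyclo[3.3.1]nonane | COCOc1c(OC)cc(CCB3C4CCCC3CCC4)c2C=CC(C)(C)Oc12 | intermediate (not isolated)
10 | 2-[7-methoxy-8-(methoxymethoxy)-2,2-dimethyl-2H-chromen-5-yl]ethan-1-ol | COCOc1c(OC)cc(CCO)c2C=CC(C)(C)Oc12 | intermediate
11 | [7-methoxy-8-(methoxymethoxy)-2,2-dimethyl-2H-chromen-5-yl]acetaldehyde | COCOc1c(OC)cc(CC=O)c2C=CC(C)(C)Oc12 | intermediate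
12 | ethynylmagnesium bromide | C#C[Mg]Br | starting material
13 | 1-[7-methoxy-8-(methoxymethoxy)-2,2-dimethyl-2H-chromen-5-yl]but-3-yn-2-ol (racemic) | COCOc1c(OC)cc(CC(O)C#C)c2C=CC(C)(C)Oc12 | intermediate
14 | 1-[7-methoxy-8-(methoxymethoxy)-2,2-dimethyl-2H-chromen-5-yl]but-3-yn-2-one | COCOc1c(OC)cc(CC(=O)C#C)c2C=CC(C)(C)Oc12 | intermediate
15 | methyl acetoacetate | CC(=O)CC(=O)OC | starting material
16 | methyl 3-[(trimethylsilyl)oxy]but-2-enoate (E/Z mixture) | COC(=O)C=C(C)O[Si](C)(C)C | intermediate
17 | lithium 1-methoxy-3-[(trimethylsilyl)oxy]buta-1,3-dien-1-olate | [Li+].[O-]C(OC)=CC(=C)O[Si](C)(C)C | intermediate (not isolated)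
18 | (1Z)-1-methoxy-1,3-bis[(trimethylsilyl)oxy]buta-1,3-diene | CO/C(O[Si](C)(C)C)=C/C(=C)O[Si](C)(C)C | intermediate
19 | 1-{6-methoxy-4,6-bis[(trimethylsilyl)oxy]cyclohexa-1,4-dien-1-yl}-2-[7-methoxy-8-(methoxymethoxy)-2,2-dimethyl-2H-chromen-5-yl]ethan-1-one (racemic) | COC1(O[Si](C)(C)C)C=C(O[Si](C)(C)C)CC=C1C(=O)Cc1cc(OC)c(OCOC)c2OC(C)(C)C=Cc12 | intermediate (not isolated)
20 | 1-{2,4-bis[(trimethylsilyl)oxy]phenyl}-2-[7-methoxy-8-(methoxymethoxy)-2,2-dimethyl-2H-chromen-5-yl]ethan-1-one | C[Si](C)(C)Oc1ccc(C(=O)Cc2cc(OC)c(OCOC)c3OC(C)(C)C=Cc23)c(O[Si](C)(C)C)c1 | intermediate (not isolated)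
21 | 1-(2,4-dihydroxyphenyl)-2-[7-methoxy-8-(methoxymethoxy)-2,2-dimethyl-2H-chromen-5-yl]ethan-1-one | COCOc1c(OC)cc(CC(=O)c2ccc(O)cc2O)c2C=CC(C)(C)Oc12 | intermediate
22 | 1-(2,4-dihydroxyphenyl)-3-(dimethylamino)-2-[7-methoxy-8-(methoxymethoxy)-2,2-dimethyl-2H-chromen-5-yl]prop-2-en-1-one | CN(C)C=C(C(=O)c1ccc(O)cc1O)c1cc(OC)c(OCOC)c2OC(C)(C)C=Cc12 | intermediate (not isolated)
23 | 7-hydroxy-3-[7-methoxy-8-(methoxymethoxy)-2,2-dimethyl-2H-chromen-5-yl]-4H-chromen-4-one | COCOc1c(OC)cc(-c2coc3cc(O)ccc3c2=O)c2C=CC(C)(C)Oc12 | intermediate
24 | 7-hydroxy-3-(8-hydroxy-7-methoxy-2,2-dimethyl-2H-chromen-5-yl)-4H-chromen-4-one | COc1cc(-c2coc3cc(O)ccc3c2=O)c2c(c1O)OC(C)(C)C=C2 | target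

## Step count and least certain steps

Total step count: 13. Longest linear sequence: 11 steps (steps 1 to 8 and 11 to 13, from 5-hydroxyvanillin 1); the diene branch (steps 9 and 10) joins at step 11.

**Step 11 (key step).** The most likely failure is enolisation of the ynone at its benzylic CH2, with silyl transfer from the ketene acetal or Michael oligomerisation, running ahead of cycloaddition. A stepwise attack at the carbonyl carbon could also divert material to a [3+3] product. The fallback sets out from aldehyde 11 and comes back at 21, with ring A brought in preformed. 4-Bromoresorcinol is bis-allylated (allyl bromide, K2CO3, acetone) to 1-bromo-2,4-bis(prop-2-en-1-yloxy)benzene F1. Bromine–lithium exchange (n-BuLi, THF, −78 °C) gives [2,4-bis(prop-2-en-1-yloxy)phenyl]lithium F2, which adds to 11 to give 1-[2,4-bis(prop-2-en-1-yloxy)phenyl]-2-[7-methoxy-8-(methoxymethoxy)-2,2-dimethyl-2H-chromen-5-yl]ethan-1-ol F3. Dess–Martin oxidation gives 1-[2,4-bis(prop-2-en-1-yloxy)phenyl]-2-[7-methoxy-8-(methoxymethoxy)-2,2-dimethyl-2H-chromen-5-yl]ethan-1-one F4. Pd(PPh3)4, a zerovalent palladium complex, with morpholine in THF then removes both allyl groups under neutral conditions, which spare the MOM acetal and ring D, and gives 21.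

**Step 8.** The terminal ynone can enolise at its doubly activated CH2 and polymerise by conjugate addition during oxidation, chromatography or storage. The fallback sets out from 11 and comes back at 14. Commercial lithium (trimethylsilyl)acetylide adds to 11 to give 1-[7-methoxy-8-(methoxymethoxy)-2,2-dimethyl-2H-chromen-5-yl]-4-(trimethylsilyl)but-3-yn-2-ol F5. Dess–Martin oxidation gives the more robust, storable 1-[7-methoxy-8-(methoxymethoxy)-2,2-dimethyl-2H-chromen-5-yl]-4-(trimethylsilyl)but-3-yn-2-one F6. Na2B4O7 in aqueous methanol removes the silyl group and releases 14 immediately before step 11.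

**Step 12.** The formamide acetal can O-methylate the acidic para hydroxyl, or the reaction can stall at the enaminone because the CH2 is flanked by a ring substituted at both ortho positions. The fallback sets out from 21 and comes back at 24. The para hydroxyl, the one not hydrogen-bonded to the ketone, is protected selectively (MOMCl, K2CO3, acetone) to give 1-[2-hydroxy-4-(methoxymethoxy)phenyl]-2-[7-methoxy-8-(methoxymethoxy)-2,2-dimethyl-2H-chromen-5-yl]ethan-1-one F7. DMF dimethyl acetal gives the enaminone 3-(dimethylamino)-1-[2-hydroxy-4-(methoxymethoxy)phenyl]-2-[7-methoxy-8-(methoxymethoxy)-2,2-dimethyl-2H-chromen-5-yl]prop-2-en-1-one F8, which is not isolated, and from it 7-(methoxymethoxy)-3-[7-methoxy-8-(methoxymethoxy)-2,2-dimethyl-2H-chromen-5-yl]-4H-chromen-4-one F9. Methanolic HCl as in step 13 removes both acetals, closes any enaminone left uncyclised, and gives 24.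

**Step 5.** The borane may also add to the chromene double bond, or oxidation of the hindered borane may be incomplete. The fallback sets out from 7 and comes back at 11. A Wittig reaction with the ylide from (methoxymethyl)triphenylphosphonium chloride and KOtBu gives the enol ether 7-methoxy-5-(2-methoxyethenyl)-8-(methoxymethoxy)-2,2-dimethyl-2H-chromene F10 (E/Z mixture). Closely followed hydrolysis with dilute aqueous HCl in THF at rt gives 11. This is one step shorter but brings acid into contact with the MOM acetal.

## Further compounds

F1 | step 11 | 1-bromo-2,4-bis(prop-2-en-1-yloxy)benzene | C=CCOc1ccc(Br)c(OCC=C)c1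
F2 | step 11 | [2,4-bis(prop-2-en-1-yloxy)phenyl]lithium | C=CCOc1ccc([Li])c(OCC=C)c1
F3 | step 11 | 1-[2,4-bis(prop-2-en-1-yloxy)phenyl]-2-[7-methoxy-8-(methoxymethoxy)-2,2-dimethyl-2H-chromen-5-yl]ethan-1-ol (racemic) | C=CCOc1ccc(C(O)Cc2cc(OC)c(OCOC)c3OC(C)(C)C=Cc23)c(OCC=C)c1
F4 | step 11 | 1-[2,4-bis(prop-2-en-1-yloxy)phenyl]-2-[7-methoxy-8-(methoxymethoxy)-2,2-dimethyl-2H-chromen-5-yl]ethan-1-one | C=CCOc1ccc(C(=O)Cc2cc(OC)c(OCOC)c3OC(C)(C)C=Cc23)c(OCC=C)c1
F5 | step 8 | 1-[7-methoxy-8-(methoxymethoxy)-2,2-dimethyl-2H-chromen-5-yl]-4-(trimethylsilyl)but-3-yn-2-ol (racemic) | COCOc1c(OC)cc(CC(O)C#C[Si](C)(C)C)c2C=CC(C)(C)Oc12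
F6 | step 8 | 1-[7-methoxy-8-(methoxymethoxy)-2,2-dimethyl-2H-chromen-5-yl]-4-(trimethylsilyl)but-3-yn-2-one | COCOc1c(OC)cc(CC(=O)C#C[Si](C)(C)C)c2C=CC(C)(C)Oc12
F7 | step 12 | 1-[2-hydroxy-4-(methoxymethoxy)phenyl]-2-[7-methoxy-8-(methoxymethoxy)-2,2-dimethyl-2H-chromen-5-yl]ethan-1-one | COCOc1ccc(C(=O)Cc2cc(OC)c(OCOC)c3OC(C)(C)C=Cc23)c(O)c1
F8 | step 12 | 3-(dimethylamino)-1-[2-hydroxy-4-(methoxymethoxy)phenyl]-2-[7-methoxy-8-(methoxymethoxy)-2,2-dimethyl-2H-chromen-5-yl]prop-2-en-1-one | CN(C)C=C(C(=O)c1ccc(OCOC)cc1O)c1cc(OC)c(OCOC)c2OC(C)(C)C=Cc12
F9 | step 12 | 7-(methoxymethoxy)-3-[7-methoxy-8-(methoxymethoxy)-2,2-dimethyl-2H-chromen-5-yl]-4H-chromen-4-one | COCOc1ccc2c(c1)occ(-c1cc(OC)c(OCOC)c3OC(C)(C)C=Cc13)c2=O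
F10 | step 5 | 7-methoxy-5-(2-methoxyethenyl)-8-(methoxymethoxy)-2,2-dimethyl-2H-chromene (E/Z mixture) | COCOc1c(OC)cc(C=COC)c2C=CC(C)(C)Oc12
A1 | alternative 1 | 7-(benzyloxy)-3-(3,4-dihydroxy-5-methoxyphenyl)-4H-chromen-4-one | COc1cc(-c2coc3cc(OCc4ccccc4)ccc3c2=O)cc(O)c1O
A2 | alternative 1 | 1-[4-(benzyloxy)-2-hydroxyphenyl]ethan-1-one | CC(=O)c1ccc(OCc2ccccc2)cc1O
A3 | alternative 1 | 3-methoxybenzene-1,2-diol (3-methoxycatechol) | COc1cccc(O)c1O
A4 | alternative 1 | 3-methoxycyclohexa-3,5-diene-1,2-dione | COC1=CC=CC(=O)C1=O
A5 | alternative 1 | (2E)-1-[4-(benzyloxy)-2-hydroxyphenyl]-3-(dimethylamino)prop-2-en-1-one | CN(C)/C=C/C(=O)c1ccc(OCc2ccccc2)cc1O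
A6 | alternative 2 | 7-methoxy-8-(methoxymethoxy)-2,2-dimethyl-2H-chromene-5-carbaldehyde | COCOc1c(OC)cc(C=O)c2C=CC(C)(C)Oc12
A7 | alternative 2 | 3-bromo-2-[(1Z)-3-hydroxy-3-methylbut-1-en-1-yl]-5-methoxy-4-(methoxymethoxy)benzaldehyde | COCOc1c(OC)cc(C=O)c(/C=C\C(C)(C)O)c1Br
A8 | alternative 2 | 3-bromo-4-hydroxy-5-methoxybenzaldehyde (5-bromovanillin) | COc1cc(C=O)cc(Br)c1O
A9 | alternative 3 | 7-(benzyloxy)-3-[8-(benzyloxy)-7-methoxy-2,2-dimethyl-2H-chromen-5-yl]-4H-chromen-4-one | COc1cc(-c2coc3cc(OCc4ccccc4)ccc3c2=O)c2C=CC(C)(C)Oc2c1OCc1ccccc1
A10 | alternative 3 | 7-(benzyloxy)-3-{4-(benzyloxy)-3-methoxy-5-[(2-methylbut-3-yn-2-yl)oxy]phenyl}-4H-chromen-4-one | COc1cc(-c2coc3cc(OCc4ccccc4)ccc3c2=O)cc(OC(C)(C)C#C)c1OCc1ccccc1
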